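**Retrosynthetic overview**

1. The target is the (2R,3R)-trans flavanone 5,6-dihydroxy-2-(3-hydroxy-4-methoxyphenyl)-3,7-dimethoxychroman-4-one. Late disconnections remove the O5 methyl and both O-benzyl groups, the O3 methyl, the C3–O bond (enol ether oxidation anti to the C2 aryl) and the C4 carbonyl (benzylic oxidation), leading back to a (2S)-flavan whose only stereocentre is C2.
2. Feature used: O1 (on C8a) and C4 (on C4a) are ortho on the trioxygenated ring A, so O1=C8a–C4a=C4 is the oxadiene of an ortho-quinone methide. C2 is benzylic to ring B and para to its 4'-methoxy group, so C2–C3 can come from a correctly polarised styrene.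
3. Key disconnection: C3–C4 and O1–C2 together, by enantioselective oxa-[4+2] cycloaddition of the quinone methide (from a salicyl alcohol) with the ring B styrene under a chiral BINOL-derived Brønsted acid. Rings A and B are bought; ring C is the only ring made.
4. Salicyl alcohol: syringaldehyde, benzyl ether, Baeyer–Villiger/Dakin phenol (mirror-symmetric, so ortho-formylation has one outcome), aldehyde, NaBH4. The 5- and 7-methoxy groups are told apart only at the end, because only the 5-methoxy group chelates to the C4 carbonyl.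
5. Styrene: isovanillin, benzyl ether, Wittig methylenation.

Key step: step 7

Remark on the chemistry: the sense of induction of the chiral acid in step 7 cannot be fixed in advance; whichever catalyst enantiomer favours the (2S)-flavan is taken.

**Route**

Step 1
Reactants: 1 syringaldehyde (4-hydroxy-3,5-dimethoxybenzaldehyde)
Product: 2 4-(benzyloxy)-3,5-dimethoxybenzaldehyde
Conditions: BnBr, K2CO3, DMF, 60 °C
Reagents that add atoms: benzyl bromide, BrCc1ccccc1
Why: Williamson etherification of the acidic para-formyl phenol masks the future 6-hydroxyl as a benzyl ether that should survive every step up to the final Lewis acid treatment.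

Step 2
Reactants: 2 4-(benzyloxy)-3,5-dimethoxybenzaldehyde
Product: 4 4-(benzyloxy)-3,5-dimethoxyphenol, via aryl formate 3 (not isolated)
Conditions: mCPBA, CH2Cl2, 0 °C → rt; then MeOH, K2CO3, rt
Reagents that add atoms: meta-chloroperoxybenzoic acid, OOC(=O)c1cccc(Cl)c1
Why: Baeyer–Villiger (Dakin-type) oxidation in which the electron-rich trialkoxyphenyl group migrates in preference to hydride, and methanolysis of the formate frees a phenol whose two ortho positions are equivalent by symmetry.

Step 3
Reactants: 4 4-(benzyloxy)-3,5-dimethoxyphenol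
Product: 6 3-(benzyloxy)-6-hydroxy-2,4-dimethoxybenzaldehyde, via magnesium salicyl alkoxide 5 (not isolated)
Conditions: MgCl2, Et3N, (CH2O)n, MeCN, reflux; 1 M HCl work-up
Reagents that add atoms: paraformaldehyde (reacting as formaldehyde), C=O
Why: Casnati–Skattebøl ortho-formylation, in which the magnesium phenoxide delivers formaldehyde only to the ortho carbon and a second formaldehyde oxidises the chelated benzylic alkoxide by hydride transfer, the symmetry of 4 allowing a single product.

Step 4
Reactants: 6 3-(benzyloxy)-6-hydroxy-2,4-dimethoxybenzaldehyde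
Product: 7 4-(benzyloxy)-2-(hydroxymethyl)-3,5-dimethoxyphenol
Conditions: NaBH4, THF/MeOH, 0 °C; sat. aq. NH4Cl; used at once
Reagents that add atoms: none
Why: Borohydride reduction of the aldehyde, kept cold and worked up near neutral pH because this salicyl alcohol ionises easily to the quinone methide that step 7 is meant to use.

Step 5
Reactants: 8 isovanillin (3-hydroxy-4-methoxybenzaldehyde)
Product: 9 3-(benzyloxy)-4-methoxybenzaldehyde
Conditions: BnBr, K2CO3, DMF, 60 °C
Reagents that add atoms: benzyl bromide, BrCc1ccccc1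
Why: Williamson etherification protects the ring B phenol, which would otherwise quench the ylide of step 6 and compete as a nucleophile in step 7.

Step 6
Reactants: 9 3-(benzyloxy)-4-methoxybenzaldehyde
Product: 10 2-(benzyloxy)-4-ethenyl-1-methoxybenzene
Conditions: Ph3PCH3Br, KOtBu, THF, 0 °C → rt
Reagents that add atoms: methyltriphenylphosphonium bromide, [Br-].C[P+](c1ccccc1)(c1ccccc1)c1ccccc1
Why: Wittig methylenation of a non-enolisable aromatic aldehyde by the unstabilised ylide, driven by formation of the P=O bond.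

Step 7
Reactants: 7 4-(benzyloxy)-2-(hydroxymethyl)-3,5-dimethoxyphenol and 10 2-(benzyloxy)-4-ethenyl-1-methoxybenzene
Product: 12 (2S)-6-(benzyloxy)-2-[3-(benzyloxy)-4-methoxyphenyl]-5,7-dimethoxy-3,4-dihydro-2H-chromene, via ortho-quinone methide 11 (not isolated)
Conditions: 3,3'-bis(2,4,6-triisopropylphenyl)-1,1'-binaphthyl-2,2'-diyl N-triflylphosphoramide (5 mol %, enantiomer giving the (2S) product), 5 Å MS, CH2Cl2, −30 → 0 °C, 7 added slowly to 10 (2.5 equiv)
Reagents that add atoms: none
Why: The chiral Brønsted acid protonates the benzylic hydroxyl of 7 and water leaves easily, because that carbon is ortho to the phenol oxygen and ortho and para to the two methoxy groups; the quinone methide 11 stays hydrogen-bonded, or ion-paired in its O-protonated form, to the chiral phosphoramide anion, the stronger N-triflyl acid being chosen because this trialkoxy quinone methide is a stabilised, weak electrophile. The terminal carbon of styrene 10 attacks the methide carbon (C3–C4) and the developing benzylic cation at C2, stabilised by the para-methoxy group of ring B, is captured by O1 (O1–C2) in an asynchronous inverse-electron-demand oxa-[4+2] cycloaddition; the closest known reaction type is the chiral Brønsted acid-catalysed cycloaddition of ortho-quinone methides, generated from ortho-hydroxybenzyl alcohols, with styrenes to give 2-arylchromans. Ring C closes as the six-membered pyran ring of the cycloadduct, four atoms (O1, C8a, C4a, C4) from the heterodiene and two (C3, C2) from the alkene. The only new stereocentre, C2, is created in the O1–C2 bond-forming event at the very oxygen that carries the catalyst, so the 3,3'-aryl groups of the acid select the enantioface of the styrene and, with the appropriate catalyst enantiomer, should give (2S). The step needs regioselectivity (aryl on C2, fixed by cation stability), enantioface selectivity (catalyst) and chemoselectivity over Friedel–Crafts self-condensation of 7 at its free C6–H and over styrene oligomerisation, which slow addition of 7 to excess 10 at low temperature is meant to secure.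

Step 8
Reactants: 12 (2S)-6-(benzyloxy)-2-[3-(benzyloxy)-4-methoxyphenyl]-5,7-dimethoxy-3,4-dihydro-2H-chromene
Product: 13 (2S,4RS)-6-(benzyloxy)-2-[3-(benzyloxy)-4-methoxyphenyl]-5,7-dimethoxy-3,4-dihydro-2H-chromen-4-ol (mixture of C4 epimers)
Conditions: DDQ (1.2 equiv), CH2Cl2/pH 7 phosphate buffer (10:1), 0 °C
Reagents that add atoms: water, O
Why: Benzylic oxidation by hydride abstraction, in which DDQ takes hydride from C4 (cation stabilised by O1 and the 5-methoxy group ortho and the 7-methoxy group para to C4a) and water captures the cation before it can lose the C3 proton; C2 is untouched and the C4 configuration is erased in step 9.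

Step 9
Reactants: 13 (2S,4RS)-6-(benzyloxy)-2-[3-(benzyloxy)-4-methoxyphenyl]-5,7-dimethoxy-3,4-dihydro-2H-chromen-4-ol
Product: 14 (2S)-6-(benzyloxy)-2-[3-(benzyloxy)-4-methoxyphenyl]-5,7-dimethoxy-2,3-dihydro-4H-chromen-4-one
Conditions: Dess–Martin periodinane, NaHCO3, CH2Cl2, 0 °C → rt
Reagents that add atoms: none
Why: Dess–Martin oxidation of the secondary benzylic alcohol under buffered, non-basic conditions, so the flavanone never meets a base that could open ring C by retro-oxa-Michael reaction and racemise C2.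

Step 10
Reactants: 14 (2S)-6-(benzyloxy)-2-[3-(benzyloxy)-4-methoxyphenyl]-5,7-dimethoxy-2,3-dihydro-4H-chromen-4-one
Product: 15 (2S)-6-(benzyloxy)-2-[3-(benzyloxy)-4-methoxyphenyl]-5,7-dimethoxy-4-[(trimethylsilyl)oxy]-2H-chromene
Conditions: TMSOTf, Et3N, CH2Cl2, −78 → 0 °C; pentane, cold aq. NaHCO3 wash; used crude
Reagents that add atoms: trimethylsilyl triflate, C[Si](C)(C)OS(=O)(=O)C(F)(F)F
Why: Soft enolisation (silyl triflate on the carbonyl oxygen, then removal of H3 by the amine) gives the silyl enol ether without a free enolate that could expel O1 and scramble C2.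

Step 11
Reactants: 15 (2S)-6-(benzyloxy)-2-[3-(benzyloxy)-4-methoxyphenyl]-5,7-dimethoxy-4-[(trimethylsilyl)oxy]-2H-chromene
Product: 17 (2R,3R)-6-(benzyloxy)-2-[3-(benzyloxy)-4-methoxyphenyl]-3-hydroxy-5,7-dimethoxy-2,3-dihydro-4H-chromen-4-one, via silyloxy epoxide 16 (not isolated)
Conditions: DMDO (acetone solution), CH2Cl2, −78 → −20 °C; then 10% aq. citric acid, THF, 0 °C
Reagents that add atoms: dimethyldioxirane, CC1(C)OO1
Why: Rubottom oxidation, in which the neutral dioxirane epoxidises the enol ether on the face opposite the C2 aryl group and acidic hydrolysis of the silyloxy oxirane gives the ketone with the 3-hydroxyl trans to the aryl group, which is (2R,3R) (the C2 descriptor changes only because C3 gains priority).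

Step 12
Reactants: 17 (2R,3R)-6-(benzyloxy)-2-[3-(benzyloxy)-4-methoxyphenyl]-3-hydroxy-5,7-dimethoxy-2,3-dihydro-4H-chromen-4-one
Product: 18 (2R,3R)-6-(benzyloxy)-2-[3-(benzyloxy)-4-methoxyphenyl]-3,5,7-trimethoxy-2,3-dihydro-4H-chromen-4-one
Conditions: MeOTf, 2,6-di-tert-butyl-4-methylpyridine, CH2Cl2, 0 °C → rt
Reagents that add atoms: methyl triflate, COS(=O)(=O)C(F)(F)F
Why: O-Alkylation of the secondary alcohol by a strong methylating agent with a hindered, non-nucleophilic pyridine as proton trap, so no enolate forms and neither C3 epimerisation, ring-opening nor dehydrogenation to the flavonol is invited.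

Step 13
Reactants: 18 (2R,3R)-6-(benzyloxy)-2-[3-(benzyloxy)-4-methoxyphenyl]-3,5,7-trimethoxy-2,3-dihydro-4H-chromen-4-one
Product: 19 (2R,3R)-5,6-dihydroxy-2-(3-hydroxy-4-methoxyphenyl)-3,7-dimethoxy-2,3-dihydro-4H-chromen-4-one
Conditions: BCl3 (1 M in CH2Cl2, 6 equiv), C6HMe5 (6 equiv), CH2Cl2, −78 → 0 °C; MeOH quench
Reagents that add atoms: none
Why: Lewis acid ether cleavage, in which BCl3 removes both benzyl groups (benzyl cations trapped by pentamethylbenzene) and, through the six-membered chelate between the C4 carbonyl and O5, the peri 5-methyl ether, while the unchelated 7- and 4'-methyl ethers and the aliphatic 3-methyl ether should react more slowly at or below 0 °C.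

**Compound list**

1 | syringaldehyde (4-hydroxy-3,5-dimethoxybenzaldehyde) | COc1cc(C=O)cc(OC)c1O | starting material
2 | 4-(benzyloxy)-3,5-dimethoxybenzaldehyde | COc1cc(C=O)cc(OC)c1OCc1ccccc1 | intermediate
3 | 4-(benzyloxy)-3,5-dimethoxyphenyl formate | COc1cc(OC=O)cc(OC)c1OCc1ccccc1 | intermediate
4 | 4-(benzyloxy)-3,5-dimethoxyphenol | COc1cc(O)cc(OC)c1OCc1ccccc1 | intermediate
5 | magnesium salt (phenoxide and alkoxide) of 4-(benzyloxy)-2-(hydroxymethyl)-3,5-dimethoxyphenol | [Mg+2].[O-]Cc1c([O-])cc(OC)c(OCc2ccccc2)c1OC | intermediate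
6 | 3-(benzyloxy)-6-hydroxy-2,4-dimethoxybenzaldehyde | O=Cc1c(O)cc(OC)c(OCc2ccccc2)c1OC | intermediate
7 | 4-(benzyloxy)-2-(hydroxymethyl)-3,5-dimethoxyphenol | OCc1c(O)cc(OC)c(OCc2ccccc2)c1OC | intermediate
8 | isovanillin (3-hydroxy-4-methoxybenzaldehyde) | COc1ccc(C=O)cc1O | starting material
9 | 3-(benzyloxy)-4-methoxybenzaldehyde | COc1ccc(C=O)cc1OCc1ccccc1 | intermediate
10 | 2-(benzyloxy)-4-ethenyl-1-methoxybenzene | C=Cc1ccc(OC)c(OCc2ccccc2)c1 | intermediate
11 | 4-(benzyloxy)-3,5-dimethoxy-6-methylidenecyclohexa-2,4-dien-1-one (ortho-quinone methide) | C=C1C(=O)C=C(OC)C(OCc2ccccc2)=C1OC | intermediate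
12 | (2S)-6-(benzyloxy)-2-[3-(benzyloxy)-4-methoxyphenyl]-5,7-dimethoxy-3,4-dihydro-2H-chromene | COc1ccc([C@H]2Oc3cc(OC)c(OCc4ccccc4)c(OC)c3CC2)cc1OCc1ccccc1 | intermediate
13 | (2S,4RS)-6-(benzyloxy)-2-[3-(benzyloxy)-4-methoxyphenyl]-5,7-dimethoxy-3,4-dihydro-2H-chromen-4-ol (C4 epimers) | COc1ccc([C@H]2Oc3cc(OC)c(OCc4ccccc4)c(OC)c3C(O)C2)cc1OCc1ccccc1 | intermediate
14 | (2S)-6-(benzyloxy)-2-[3-(benzyloxy)-4-methoxyphenyl]-5,7-dimethoxy-2,3-dihydro-4H-chromen-4-one | COc1ccc([C@H]2Oc3cc(OC)c(OCc4ccccc4)c(OC)c3C(=O)C2)cc1OCc1ccccc1 | intermediate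
15 | (2S)-6-(benzyloxy)-2-[3-(benzyloxy)-4-methoxyphenyl]-5,7-dimethoxy-4-[(trimethylsilyl)oxy]-2H-chromene | COc1ccc([C@H]2Oc3cc(OC)c(OCc4ccccc4)c(OC)c3C(O[Si](C)(C)C)=C2)cc1OCc1ccccc1 | intermediate
16 | 3,4-epoxide of 15, oxirane oxygen on the face anti to the C2 aryl group, trimethylsilyloxy group on C4 | COc1ccc([C@H]2Oc3cc(OC)c(OCc4ccccc4)c(OC)c3[C@]5(O[Si](C)(C)C)O[C@H]25)cc1OCc1ccccc1 | intermediate
17 | (2R,3R)-6-(benzyloxy)-2-[3-(benzyloxy)-4-methoxyphenyl]-3-hydroxy-5,7-dimethoxy-2,3-dihydro-4H-chromen-4-one | COc1ccc([C@H]2Oc3cc(OC)c(OCc4ccccc4)c(OC)c3C(=O)[C@@H]2O)cc1OCc1ccccc1 | intermediate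
18 | (2R,3R)-6-(benzyloxy)-2-[3-(benzyloxy)-4-methoxyphenyl]-3,5,7-trimethoxy-2,3-dihydro-4H-chromen-4-one | COc1ccc([C@H]2Oc3cc(OC)c(OCc4ccccc4)c(OC)c3C(=O)[C@@H]2OC)cc1OCc1ccccc1 | intermediate
19 | (2R,3R)-5,6-dihydroxy-2-(3-hydroxy-4-methoxyphenyl)-3,7-dimethoxy-2,3-dihydro-4H-chromen-4-one | COc1ccc([C@H]2Oc3cc(OC)c(O)c(O)c3C(=O)[C@@H]2OC)cc1O | target

**Step count and risks**

Total step count: 13. Longest linear sequence: 11 steps (steps 1–4 and 7–13, from syringaldehyde); the isovanillin branch contributes steps 5 and 6.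

Steps most likely to fail:

Step 7. The chiral acid may discriminate poorly between the enantiofaces of a styrene that carries no hydrogen-bond donor. The quinone methide may also be consumed by Friedel–Crafts self-condensation onto the electron-rich ring of 7, and the styrene by acid-induced oligomerisation. The fallback sets out from aldehyde 6 and returns at flavan 12, closing ring C by the O1–C2 bond alone. Commercial 1-(3-hydroxy-4-methoxyphenyl)ethan-1-one is benzylated (BnBr, K2CO3, DMF) to 1-[3-(benzyloxy)-4-methoxyphenyl]ethan-1-one F1. Claisen–Schmidt condensation of F1 with 6 (KOH, EtOH, rt → 50 °C) should give (E)-3-[3-(benzyloxy)-6-hydroxy-2,4-dimethoxyphenyl]-1-[3-(benzyloxy)-4-methoxyphenyl]prop-2-en-1-one F2. Hydrogenation of the C=C bond only (H2, RhCl(PPh3)3, PhH/EtOH) gives 3-[3-(benzyloxy)-6-hydroxy-2,4-dimethoxyphenyl]-1-[3-(benzyloxy)-4-methoxyphenyl]propan-1-one F3. Corey–Bakshi–Shibata reduction ((S)-1-methyl-3,3-diphenyltetrahydro-1H,3H-pyrrolo[1,2-c][1,3,2]oxazaborole, BH3·SMe2 in excess, THF, 0 °C) should set the benzylic carbinol as (R) in (1R)-3-[3-(benzyloxy)-6-hydroxy-2,4-dimethoxyphenyl]-1-[3-(benzyloxy)-4-methoxyphenyl]propan-1-ol F4. Intramolecular Mitsunobu etherification (PPh3, DIAD, THF, 0 °C) then joins the phenol oxygen to the carbinol carbon with inversion, giving (2S)-flavan 12.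

Step 11 (with the enol silylation of step 10 that feeds it). The flavanone may open by retro-oxa-Michael reaction during enolisation and lose its C2 configuration, or the epoxidation may show a weak facial bias and give cis/trans mixtures. The fallback sets out from flavan-4-ol 13 and returns at 18, bringing in the C3 oxygen by hydroboration instead of enol oxidation. Dehydration of 13 (pyridinium p-toluenesulfonate cat., PhMe, 60 °C, 4 Å MS) gives (2S)-6-(benzyloxy)-2-[3-(benzyloxy)-4-methoxyphenyl]-5,7-dimethoxy-2H-chromene F5. Hydroboration–oxidation (BH3·THF, 0 °C; then NaOH, H2O2) should put boron on C3 from the face anti to the C2 aryl group and give the 2,3-trans alcohol (2R,3S)-6-(benzyloxy)-2-[3-(benzyloxy)-4-methoxyphenyl]-5,7-dimethoxy-3,4-dihydro-2H-chromen-3-ol F6. Williamson methylation (NaH, MeI, THF, 0 °C), with no base-sensitive ketone present, gives (2R,3S)-6-(benzyloxy)-2-[3-(benzyloxy)-4-methoxyphenyl]-3,5,7-trimethoxy-3,4-dihydro-2H-chromene F7. DDQ in CH2Cl2/pH 7 buffer oxidises C4 to (2R,3S,4RS)-6-(benzyloxy)-2-[3-(benzyloxy)-4-methoxyphenyl]-3,5,7-trimethoxy-3,4-dihydro-2H-chromen-4-ol F8, and Dess–Martin periodinane (NaHCO3, CH2Cl2) converts F8 into ketone 18.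

Step 13. Cleavage may run on beyond the peri methyl ether: the 7- and 4'-methyl ethers gain a neighbouring boron aryloxide once the benzyl groups are gone, and the 3-methyl ether can form a five-membered chelate. Benzyl cations may also re-attack the electron-rich rings. The fallback sets out from 18 and returns at 19, separating the two deprotection events. Hydrogenolysis (H2, 1 atm, Pd(OH)2/C, EtOAc, rt, stopped at the calculated uptake) removes both benzyl groups and should give (2R,3R)-6-hydroxy-2-(3-hydroxy-4-methoxyphenyl)-3,5,7-trimethoxy-2,3-dihydro-4H-chromen-4-one F9 with all four methyl ethers intact. Anhydrous MgI2 (Et2O/PhMe, 50 °C) then cleaves only the 5-methyl ether, the one that can hold magnesium in a six-membered chelate with the C4 carbonyl, to give 19.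

**Further compounds**

F1 | step 7 | 1-[3-(benzyloxy)-4-methoxyphenyl]ethan-1-one | CC(=O)c1ccc(OC)c(OCc2ccccc2)c1
F2 | step 7 | (E)-3-[3-(benzyloxy)-6-hydroxy-2,4-dimethoxyphenyl]-1-[3-(benzyloxy)-4-methoxyphenyl]prop-2-en-1-one | COc1ccc(C(=O)/C=C/c2c(O)cc(OC)c(OCc3ccccc3)c2OC)cc1OCc1ccccc1
F3 | step 7 | 3-[3-(benzyloxy)-6-hydroxy-2,4-dimethoxyphenyl]-1-[3-(benzyloxy)-4-methoxyphenyl]propan-1-one | COc1ccc(C(=O)CCc2c(O)cc(OC)c(OCc3ccccc3)c2OC)cc1OCc1ccccc1
F4 | step 7 | (1R)-3-[3-(benzyloxy)-6-hydroxy-2,4-dimethoxyphenyl]-1-[3-(benzyloxy)-4-methoxyphenyl]propan-1-ol | COc1ccc([C@H](O)CCc2c(O)cc(OC)c(OCc3ccccc3)c2OC)cc1OCc1ccccc1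
F5 | step 11 | (2S)-6-(benzyloxy)-2-[3-(benzyloxy)-4-methoxyphenyl]-5,7-dimethoxy-2H-chromene | COc1ccc([C@H]2Oc3cc(OC)c(OCc4ccccc4)c(OC)c3C=C2)cc1OCc1ccccc1
F6 | step 11 | (2R,3S)-6-(benzyloxy)-2-[3-(benzyloxy)-4-methoxyphenyl]-5,7-dimethoxy-3,4-dihydro-2H-chromen-3-ol | COc1ccc([C@H]2Oc3cc(OC)c(OCc4ccccc4)c(OC)c3C[C@@H]2O)cc1OCc1ccccc1
F7 | step 11 | (2R,3S)-6-(benzyloxy)-2-[3-(benzyloxy)-4-methoxyphenyl]-3,5,7-trimethoxy-3,4-dihydro-2H-chromene | COc1ccc([C@H]2Oc3cc(OC)c(OCc4ccccc4)c(OC)c3C[C@@H]2OC)cc1OCc1ccccc1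
F8 | step 11 | (2R,3S,4RS)-6-(benzyloxy)-2-[3-(benzyloxy)-4-methoxyphenyl]-3,5,7-trimethoxy-3,4-dihydro-2H-chromen-4-ol (C4 epimers) | COc1ccc([C@H]2Oc3cc(OC)c(OCc4ccccc4)c(OC)c3C(O)[C@@H]2OC)cc1OCc1ccccc1
F9 | step 13 | (2R,3R)-6-hydroxy-2-(3-hydroxy-4-methoxyphenyl)-3,5,7-trimethoxy-2,3-dihydro-4H-chromen-4-one | COc1ccc([C@H]2Oc3cc(OC)c(O)c(OC)c3C(=O)[C@@H]2OC)cc1O
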